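**Retrosynthetic overview**
- Target ⇐ hexabenzyl (E)-chalcone: one hydrogenation saturates the enone C=C and removes all six benzyl ethers.
- Chalcone ⇐ Claisen–Schmidt aldol condensation of a 7-acetyl-3-aroyl-2-arylbenzofuran with 4-(benzyloxy)benzaldehyde; this forms the key Cα–Cβ bond of the dihydrochalcone arm.
- 3-Aroyl-2-arylbenzofuran ⇐ palladium-catalysed carbonylative heteroannulation of an o-alkynylphenol, 2,4-bis(benzyloxy)-1-iodobenzene and CO.
- o-Alkynylphenol ⇐ Sonogashira coupling of iodinated 4,6-di-O-benzyl phloroacetophenone with 4-(benzyloxy)phenylacetylene, which is made from the same aldehyde; the aryl iodide comes from resorcinol.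
- Ring order: all four benzene rings are bought; the furan ring is the only ring formed (step 9).

Assumption: the target has no stereocentre (its SMILES carries no stereodescriptor), so the achiral compound itself is the required single stereoisomer; the only stereo-element in the route is the transient (E)-alkene of the chalcone.

**Step 1**
Reactants: 1 1-(2,4,6-trihydroxyphenyl)ethan-1-one (phloroacetophenone, dried monohydrate)
Product: 2 1-[2,4-bis(benzyloxy)-6-hydroxyphenyl]ethan-1-one
Conditions: BnBr (2.05 equiv), K2CO3 (2.2 equiv), DMF, 0 °C to rt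
Reagents that add atoms: benzyl bromide, BrCc1ccccc1
Why: Williamson ether synthesis in which the para hydroxyl and one ortho hydroxyl are alkylated while the last hydroxyl, chelated to the acetyl carbonyl by an intramolecular hydrogen bond, is the least nucleophilic and stays free.

**Step 2**
Reactants: 2 1-[2,4-bis(benzyloxy)-6-hydroxyphenyl]ethan-1-one
Product: 3 1-[4,6-bis(benzyloxy)-2-hydroxy-3-iodophenyl]ethan-1-one
Conditions: NIS (1.05 equiv), DMF, 0 °C to rt, dark
Reagents that add atoms: N-iodosuccinimide, O=C1CCC(=O)N1I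
Why: Electrophilic aromatic iodination, expected by analogy with hydrogen-bonded 2-hydroxy-4,6-dialkoxyaryl ketones to go ortho to the free phenol rather than into the more crowded position between the two benzyloxy groups.

**Step 3**
Reactants: 3 1-[4,6-bis(benzyloxy)-2-hydroxy-3-iodophenyl]ethan-1-one
Product: 4 2-acetyl-3,5-bis(benzyloxy)-6-iodophenyl acetate
Conditions: Ac2O, pyridine, DMAP (cat.), rt to 40 °C
Reagents that add atoms: acetic anhydride, CC(=O)OC(C)=O
Why: DMAP-catalysed O-acetylation (nucleophilic acyl transfer) masks the phenol so that the coming alkyne coupling cannot run on to an unwanted 3-unsubstituted benzofuran.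

**Step 4**
Reactants: 5 4-(benzyloxy)benzaldehyde
Product: 7 1-(benzyloxy)-4-ethynylbenzene, via diazoalkene 6 (not isolated)
Conditions: Ohira–Bestmann reagent (1.2 equiv), K2CO3 (2 equiv), MeOH–THF, 0 °C to rt
Reagents that add atoms: dimethyl (1-diazo-2-oxopropyl)phosphonate (Ohira–Bestmann reagent), CC(=O)C(=[N+]=[N-])P(=O)(OC)OC
Why: Seyferth–Gilbert homologation in its Ohira–Bestmann form, in which the diazophosphonate anion made in situ olefinates the aldehyde in Horner–Wadsworth–Emmons fashion and the diazoalkene loses N2 with a 1,2-hydrogen shift to give the terminal alkyne under conditions that benzyl ethers tolerate.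

**Step 5**
Reactants: 4 2-acetyl-3,5-bis(benzyloxy)-6-iodophenyl acetate; 7 1-(benzyloxy)-4-ethynylbenzene
Product: 8 2-acetyl-3,5-bis(benzyloxy)-6-{[4-(benzyloxy)phenyl]ethynyl}phenyl acetate
Conditions: PdCl2(PPh3)2 (5 mol %), CuI (10 mol %), Et3N, DMF, 60 °C, argon, slow addition of 7
Reagents that add atoms: none
Why: Sonogashira coupling, in which the aryl iodide undergoes oxidative addition readily despite its two ortho substituents, and the tertiary amine base leaves the aryl acetate and the methyl ketone untouched.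

**Step 6**
Reactants: 8 2-acetyl-3,5-bis(benzyloxy)-6-{[4-(benzyloxy)phenyl]ethynyl}phenyl acetate
Product: 9 1-[4,6-bis(benzyloxy)-3-{[4-(benzyloxy)phenyl]ethynyl}-2-hydroxyphenyl]ethan-1-one
Conditions: K2CO3 (cat.), MeOH–THF, 0 °C to rt, 1 h; aq. NH4Cl quench
Reagents that add atoms: none
Why: Base-catalysed transesterification (methanolysis) of the aryl acetate is fast at 0 °C, whereas 5-endo-dig closure of the weakly nucleophilic, carbonyl-chelated phenoxide onto the electron-rich alkyne needs much more forcing conditions.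

**Step 7**
Reactants: 10 benzene-1,3-diol (resorcinol)
Product: 11 1,3-bis(benzyloxy)benzene
Conditions: BnBr (2.2 equiv), K2CO3 (2.5 equiv), acetone, reflux
Reagents that add atoms: benzyl bromide, BrCc1ccccc1
Why: Double Williamson ether synthesis of an unhindered diphenol under standard carbonate conditions.

**Step 8**
Reactants: 11 1,3-bis(benzyloxy)benzene
Product: 12 2,4-bis(benzyloxy)-1-iodobenzene
Conditions: NIS (1.0 equiv), TFA (cat.), MeCN, rt
Reagents that add atoms: N-iodosuccinimide, O=C1CCC(=O)N1I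
Why: Electrophilic aromatic iodination of a 1,3-dialkoxybenzene goes to the position ortho to one ether and para to the other, because the position between the two ethers is hindered, and one equivalent of NIS limits di-iodination.

**Step 9**
Reactants: 9 1-[4,6-bis(benzyloxy)-3-{[4-(benzyloxy)phenyl]ethynyl}-2-hydroxyphenyl]ethan-1-one; 12 2,4-bis(benzyloxy)-1-iodobenzene
Product: 13 1-{4,6-bis(benzyloxy)-3-[2,4-bis(benzyloxy)benzoyl]-2-[4-(benzyloxy)phenyl]-1-benzofuran-7-yl}ethan-1-one
Conditions: Pd(PPh3)4 (5 mol %), CO (1 atm), K2CO3 (3 equiv), MeCN–THF, 50 °C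
Reagents that add atoms: carbon monoxide, [C-]#[O+]
Why: Palladium-catalysed carbonylative heteroannulation (Arcadi–Cacchi type), in which 12 adds oxidatively to zerovalent palladium, CO insertion gives an aroyl divalent-palladium species that activates the alkyne for anti attack by the phenoxide, and reductive elimination closes the furan ring with the aroyl group at C3 and the aryl group at C2.

**Step 10**
Reactants: 13 1-{4,6-bis(benzyloxy)-3-[2,4-bis(benzyloxy)benzoyl]-2-[4-(benzyloxy)phenyl]-1-benzofuran-7-yl}ethan-1-one; 5 4-(benzyloxy)benzaldehyde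
Product: 15 (2E)-1-{4,6-bis(benzyloxy)-3-[2,4-bis(benzyloxy)benzoyl]-2-[4-(benzyloxy)phenyl]-1-benzofuran-7-yl}-3-[4-(benzyloxy)phenyl]prop-2-en-1-one, via aldol adduct 14 (not isolated)
Conditions: KOH (50 % aq., excess), EtOH–THF, rt, 24–48 h
Reagents that add atoms: none
Why: Claisen–Schmidt crossed aldol condensation, in which the 7-acetyl group is the only enolisable carbonyl and the aldehyde cannot enolise, so the enolate adds to the aldehyde and the aldol adduct loses water by E1cB to the thermodynamically favoured (E)-enone, forming the Cα–Cβ bond that joins the benzofuran core to the last aryl fragment.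

**Step 11**
Reactants: 15 (2E)-1-{4,6-bis(benzyloxy)-3-[2,4-bis(benzyloxy)benzoyl]-2-[4-(benzyloxy)phenyl]-1-benzofuran-7-yl}-3-[4-(benzyloxy)phenyl]prop-2-en-1-one
Product: 17 1-[3-(2,4-dihydroxybenzoyl)-4,6-dihydroxy-2-(4-hydroxyphenyl)-1-benzofuran-7-yl]-3-(4-hydroxyphenyl)propan-1-one, via hexabenzyl dihydrochalcone 16 (not isolated)
Conditions: H2 (1 atm), 10 % Pd/C, EtOAc–MeOH, rt, stopped once debenzylation is complete
Reagents that add atoms: none
Why: Heterogeneous catalytic hydrogenation saturates the enone C=C first and hydrogenolysis then cleaves the six benzylic C–O bonds, while the conjugated aryl ketones and the tetrasubstituted furan C2=C3 bond resist reduction at 1 atm in a neutral solvent; no stereocentre is created.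

**Compound list**
1 | 1-(2,4,6-trihydroxyphenyl)ethan-1-one (phloroacetophenone) | CC(=O)c1c(O)cc(O)cc1O | starting material
2 | 1-[2,4-bis(benzyloxy)-6-hydroxyphenyl]ethan-1-one | CC(=O)c1c(O)cc(OCc2ccccc2)cc1OCc1ccccc1 | intermediate
3 | 1-[4,6-bis(benzyloxy)-2-hydroxy-3-iodophenyl]ethan-1-one | CC(=O)c1c(O)c(I)c(OCc2ccccc2)cc1OCc1ccccc1 | intermediate
4 | 2-acetyl-3,5-bis(benzyloxy)-6-iodophenyl acetate | CC(=O)Oc1c(I)c(OCc2ccccc2)cc(OCc2ccccc2)c1C(C)=O | intermediate
5 | 4-(benzyloxy)benzaldehyde | O=Cc1ccc(OCc2ccccc2)cc1 | starting material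
6 | 1-(benzyloxy)-4-(2-diazoethenyl)benzene (diazoalkene, not isolated) | [N-]=[N+]=C=Cc1ccc(OCc2ccccc2)cc1 | intermediate
7 | 1-(benzyloxy)-4-ethynylbenzene | C#Cc1ccc(OCc2ccccc2)cc1 | intermediate
8 | 2-acetyl-3,5-bis(benzyloxy)-6-{[4-(benzyloxy)phenyl]ethynyl}phenyl acetate | CC(=O)Oc1c(C#Cc2ccc(OCc3ccccc3)cc2)c(OCc2ccccc2)cc(OCc2ccccc2)c1C(C)=O | intermediate
9 | 1-[4,6-bis(benzyloxy)-3-{[4-(benzyloxy)phenyl]ethynyl}-2-hydroxyphenyl]ethan-1-one | CC(=O)c1c(O)c(C#Cc2ccc(OCc3ccccc3)cc2)c(OCc2ccccc2)cc1OCc1ccccc1 | intermediate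
10 | benzene-1,3-diol (resorcinol) | Oc1cccc(O)c1 | starting material
11 | 1,3-bis(benzyloxy)benzene | c1ccc(COc2cccc(OCc3ccccc3)c2)cc1 | intermediate
12 | 2,4-bis(benzyloxy)-1-iodobenzene | Ic1ccc(OCc2ccccc2)cc1OCc1ccccc1 | intermediate
13 | 1-{4,6-bis(benzyloxy)-3-[2,4-bis(benzyloxy)benzoyl]-2-[4-(benzyloxy)phenyl]-1-benzofuran-7-yl}ethan-1-one | CC(=O)c1c(OCc2ccccc2)cc(OCc2ccccc2)c2c(C(=O)c3ccc(OCc4ccccc4)cc3OCc3ccccc3)c(-c3ccc(OCc4ccccc4)cc3)oc12 | intermediate
14 | 1-{4,6-bis(benzyloxy)-3-[2,4-bis(benzyloxy)benzoyl]-2-[4-(benzyloxy)phenyl]-1-benzofuran-7-yl}-3-[4-(benzyloxy)phenyl]-3-hydroxypropan-1-one (racemic aldol adduct, not isolated) | O=C(CC(O)c1ccc(OCc2ccccc2)cc1)c1c(OCc2ccccc2)cc(OCc2ccccc2)c2c(C(=O)c3ccc(OCc4ccccc4)cc3OCc3ccccc3)c(-c3ccc(OCc4ccccc4)cc3)oc12 | intermediate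
15 | (2E)-1-{4,6-bis(benzyloxy)-3-[2,4-bis(benzyloxy)benzoyl]-2-[4-(benzyloxy)phenyl]-1-benzofuran-7-yl}-3-[4-(benzyloxy)phenyl]prop-2-en-1-one | O=C(/C=C/c1ccc(OCc2ccccc2)cc1)c1c(OCc2ccccc2)cc(OCc2ccccc2)c2c(C(=O)c3ccc(OCc4ccccc4)cc3OCc3ccccc3)c(-c3ccc(OCc4ccccc4)cc3)oc12 | intermediate
16 | 1-{4,6-bis(benzyloxy)-3-[2,4-bis(benzyloxy)benzoyl]-2-[4-(benzyloxy)phenyl]-1-benzofuran-7-yl}-3-[4-(benzyloxy)phenyl]propan-1-one (hexabenzyl dihydrochalcone, not isolated) | O=C(CCc1ccc(OCc2ccccc2)cc1)c1c(OCc2ccccc2)cc(OCc2ccccc2)c2c(C(=O)c3ccc(OCc4ccccc4)cc3OCc3ccccc3)c(-c3ccc(OCc4ccccc4)cc3)oc12 | intermediate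
17 | 1-[3-(2,4-dihydroxybenzoyl)-4,6-dihydroxy-2-(4-hydroxyphenyl)-1-benzofuran-7-yl]-3-(4-hydroxyphenyl)propan-1-one (CNP0181782.0, achiral) | O=C(CCc1ccc(O)cc1)c1c(O)cc(O)c2c(C(=O)c3ccc(O)cc3O)c(-c3ccc(O)cc3)oc12 | target

**Totals**
Total step count: 11.
Longest linear sequence: 8 steps (steps 1, 2, 3, 5, 6, 9, 10, 11, from 1 to 17).

**Three steps most likely to fail, each with a fallback**

Step 9 (three-component carbonylative annulation). The risks are direct cyclisation of 9 to the 3-unsubstituted benzofuran and non-carbonylative arylation. The fallback sets out from 9 and makes the two bonds in separate operations. 5-Endo-dig iodocyclisation of 9 (I2, NaHCO3, MeCN, rt) gives 1-{4,6-bis(benzyloxy)-2-[4-(benzyloxy)phenyl]-3-iodo-1-benzofuran-7-yl}ethan-1-one F1. A carbonylative Suzuki–Miyaura coupling of this iodide with purchased [2,4-bis(benzyloxy)phenyl]boronic acid (PdCl2(dppf), K2CO3, CO 1 atm, anisole–water, 80 °C) then tolerates the methyl ketone and comes back to the route at 13.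

Step 2 (site of iodination, ortho to the free phenol versus between the two ethers, and over-iodination). The fallback sets out from 1 and reverses the order of halogenation and protection. Because the two open ring positions of 1 are equivalent, NIS (1.0 equiv, MeCN, 0 °C) can give only one mono-iodide, 1-(2,4,6-trihydroxy-3-iodophenyl)ethan-1-one F2. Williamson benzylation of this triol (BnBr 2.0 equiv, K2CO3, DMF, rt) should then take the para hydroxyl and the less hindered ortho hydroxyl. The hydroxyl wedged between iodine and the acetyl group stays free, and the route is rejoined at 3; this O-alkylation selectivity is the point to confirm by HMBC.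

Step 11 (over-reduction of an aryl ketone, or stalled removal of six benzyl groups). The fallback sets out from 15 and separates reduction from deprotection. Hydrogenation over Pd/C poisoned with Ph2S (H2 1 atm, EtOAc, rt) saturates only the enone C=C and gives 16 as an isolated compound. Non-reductive debenzylation with BCl3 and pentamethylbenzene as cation scavenger (CH2Cl2, −78 °C, then aqueous work-up) then comes back at 17; compounds outside the list: none F0.

**Further compounds**
F1 | step 9 | 1-{4,6-bis(benzyloxy)-2-[4-(benzyloxy)phenyl]-3-iodo-1-benzofuran-7-yl}ethan-1-one | CC(=O)c1c(OCc2ccccc2)cc(OCc2ccccc2)c2c(I)c(-c3ccc(OCc4ccccc4)cc3)oc12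
F2 | step 2 | 1-(2,4,6-trihydroxy-3-iodophenyl)ethan-1-one | CC(=O)c1c(O)cc(O)c(I)c1O
F0 | step 11 | none | none
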